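## Retrosynthetic overview

1. 22 ⇐ 21 (C8–B → C8–OH, phenolic acetate off) ⇐ 19 + 20 (ester at C4).
2. 19 ⇐ 18 ⇐ 16: OH-directed reduction at C4, after Cu-catalysed 1,6-borylation of the dienone (C8 oxygen carried as boron, C6=C7 in place).
3. 16 ⇐ 15: fluoride unmasks the C4 ketone and the C3 alcohol and sets the trans ring fusion.
4. 15 ⇐ 13: intramolecular Buchner reaction of an aryl α-diazoketone; the cyclopentanone and the cycloheptatriene form together (via norcaradiene 14), the m-cresol ring supplying C3a, C4–O, C5, C6–Me, C7 and C8.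
5. 13 ⇐ 10 ⇐ 8 ⇐ 6 ⇐ 4 ⇐ 1 + 2: Fries ketone, phenol-directed asymmetric allylation (sets C3), silylene (temporary ring), alkene → acid → diazoketone.

Locants for the bicyclic compounds follow azulene numbering: C1 (C=O), C3 (C(OH)iPr), C3a (H), C4 (O-acyl), C6 (Me), C8 (OH), C8a (Me). "α" is the face of the C8a methyl.

Assumption: the (S,S)-allylsilane 5 is taken to give (R)-6; if the sense of induction is the opposite, its enantiomer is used with nothing else changed.

Assumption: diazoethane 11 is used as a freshly prepared, dried ether solution (from commercial N-ethyl-N-nitrosourea and KOH).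

## Route

Step 1
Reactants: 1 3-methylphenol; 2 2-methylpropanoyl chloride
Product: 4 1-(2-hydroxy-4-methylphenyl)-2-methylpropan-1-one, via 3-methylphenyl 2-methylpropanoate 3 (not isolated)
Conditions: neat, 25 → 60 °C; then AlCl3 (1.5 equiv), 140 °C, 2 h; aq. HCl
Reagents that add atoms: 2-methylpropanoyl chloride 2, CC(C)C(Cl)=O
Why: O-acylation followed by a thermal Fries rearrangement, which at high temperature gives the chelated ortho-acylphenol with the acyl group at the less hindered ortho position (para to the methyl); no stereocentre is formed.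

Step 2
Reactants: 4 1-(2-hydroxy-4-methylphenyl)-2-methylpropan-1-one; 5 (3aS,7aS)-2-allyl-1,3-bis(4-bromobenzyl)-2-chlorooctahydro-1H-1,3,2-benzodiazasilole
Product: 6 2-[(3R)-3-hydroxy-2-methylhex-5-en-3-yl]-5-methylphenol
Conditions: 5 (1.5 equiv), CH2Cl2, 40 °C, 48 h; then 1 M HCl (diamine recovered)
Reagents that add atoms: allylsilane 5, C=CC[Si]1(Cl)N(Cc2ccc(Br)cc2)[C@H]2CCCC[C@@H]2N1Cc1ccc(Br)cc1
Why: phenol-directed enantioselective ketone allylation with a strained chiral allylchlorosilane (Leighton-type reagent), in which the phenol displaces chloride on silicon and the allyl group is delivered intramolecularly through a closed chair transition state, setting the tertiary carbinol C3 as R even with the hindered isopropyl ketone.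

Step 3
Reactants: 6 2-[(3R)-3-hydroxy-2-methylhex-5-en-3-yl]-5-methylphenol; 7 di-tert-butylsilyl bis(trifluoromethanesulfonate)
Product: 8 (4R)-2,2-di-tert-butyl-7-methyl-4-(propan-2-yl)-4-(prop-2-en-1-yl)-4H-1,3,2-benzodioxasiline
Conditions: tBu2Si(OTf)2 (1.2 equiv), 2,6-lutidine (3 equiv), DMF, 0 → 50 °C
Reagents that add atoms: di-tert-butylsilyl bis(trifluoromethanesulfonate) 7, CC(C)(C)[Si](OS(=O)(=O)C(F)(F)F)(OS(=O)(=O)C(F)(F)F)C(C)(C)C
Why: silylene protection of the phenol/tertiary-alcohol 1,3-diol, which removes both O–H groups before the carbene step and locks the C3–O bond in the arene plane; the stereocentre is untouched.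

Step 4
Reactants: 8 (4R)-2,2-di-tert-butyl-7-methyl-4-(propan-2-yl)-4-(prop-2-en-1-yl)-4H-1,3,2-benzodioxasiline
Product: 10 2-[(4R)-2,2-di-tert-butyl-7-methyl-4-(propan-2-yl)-4H-1,3,2-benzodioxasilin-4-yl]acetic acid, via benzodioxasilinyl-acetaldehyde 9 (not isolated)
Conditions: O3, MeCN/H2O 9:1, 0 °C; then NaClO2, NaH2PO4, 30% H2O2, 0 → 20 °C (one pot)
Reagents that add atoms: ozone, [O-][O+]=O; sodium chlorite, [Na+].[O-]Cl=O
Why: ozonolysis in wet acetonitrile gives the aldehyde directly and chlorite (Pinnick-type) oxidation in the same pot gives the acid, the terminal alkene reacting far faster with ozone than the silyloxy arene; C3 is untouched.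

Step 5
Reactants: 10 2-[(4R)-2,2-di-tert-butyl-7-methyl-4-(propan-2-yl)-4H-1,3,2-benzodioxasilin-4-yl]acetic acid; 11 diazoethane
Product: 13 3-diazo-1-[(4R)-2,2-di-tert-butyl-7-methyl-4-(propan-2-yl)-4H-1,3,2-benzodioxasilin-4-yl]butan-2-one, via acid chloride 12 (not isolated)
Conditions: 1-chloro-N,N,2-trimethylprop-1-en-1-amine (1.2 equiv), CH2Cl2, 0 → 20 °C; then CH3CHN2 (3 equiv), Et2O, −20 → 0 °C
Reagents that add atoms: diazoethane 11, CC=[N+]=[N-]; 1-chloro-N,N,2-trimethylprop-1-en-1-amine, CC(C)=C(Cl)N(C)C (chlorine of 12 only)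
Why: neutral acid chloride formation (Ghosez reagent, no HCl near the benzylic silyl ether) and C-acylation of diazoethane (Arndt–Eistert-type diazoketone synthesis, excess diazoethane taking up HCl) give the α-methyl-α-diazoketone; no stereocentre changes.

Step 6
Reactants: 13 3-diazo-1-[(4R)-2,2-di-tert-butyl-7-methyl-4-(propan-2-yl)-4H-1,3,2-benzodioxasilin-4-yl]butan-2-one
Product: 15 (3R,8aR)-3,4-[(di-tert-butylsilanediyl)bis(oxy)]-6,8a-dimethyl-3-(propan-2-yl)-3,8a-dihydroazulen-1(2H)-one, via norcaradiene 14 (not isolated)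
Conditions: Rh2(OAc)4 (1 mol%), CH2Cl2, 40 °C, slow addition (5 mM)
Reagents that add atoms: none
Why: intramolecular Buchner reaction, in which the rhodium carbenoid cyclopropanates the unsubstituted ipso/ortho edge of the arene (closing the cyclopentanone) and the norcaradiene opens by 6π electrocyclisation to the cycloheptatriene, creating quaternary C8a; because the silylene ring holds the C3–O bond in the arene plane, the tether reaches only the face anti to the isopropyl group and the C8a methyl ends up cis to the C3 oxygen, while the tBu2Si group shields the oxygenated edge and the oxygen on C3 deactivates the isopropyl C–H towards insertion.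

Step 7
Reactants: 15 (3R,8aR)-3,4-[(di-tert-butylsilanediyl)bis(oxy)]-6,8a-dimethyl-3-(propan-2-yl)-3,8a-dihydroazulen-1(2H)-one
Product: 16 (3R,3aR,8aR)-3-hydroxy-6,8a-dimethyl-3-(propan-2-yl)-2,3,3a,8a-tetrahydroazulene-1,4-dione
Conditions: HF·pyridine (excess), pyridine, THF, 0 → 20 °C
Reagents that add atoms: none
Why: fluoride cleavage of the silylene frees the tertiary alcohol and the C4 enol, which tautomerises to the dienone, and the epimerisable C3a–H (α to the ketone) is expected to settle trans to the C8a methyl, both because the twisted cyclohepta-2,4-dienone and the cyclopentanone fit that fusion best and because the first-formed bulky fluorosilyl ether on the α face steers protonation to the β face.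

Step 8
Reactants: 16 (3R,3aR,8aR)-3-hydroxy-6,8a-dimethyl-3-(propan-2-yl)-2,3,3a,8a-tetrahydroazulene-1,4-dione; 17 bis(pinacolato)diboron
Product: 18 (3R,3aR,8R,8aR)-3-hydroxy-6,8a-dimethyl-3-(propan-2-yl)-8-(4,4,5,5-tetramethyl-1,3,2-dioxaborolan-2-yl)-2,3,3a,5,8,8a-hexahydroazulene-1,4-dione
Conditions: CuCl (5 mol%), Xantphos (5 mol%), NaOtBu (10 mol%), B2pin2 (1.2 equiv), MeOH (2 equiv), THF, 0 °C
Reagents that add atoms: bis(pinacolato)diboron 17, CC1(C)OB(OC1(C)C)B1OC(C)(C)C(C)(C)O1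
Why: copper-catalysed 1,6-conjugate borylation of the dienone, in which Cu–Bpin adds to the δ-carbon C8 (the β-carbon C6 is fully substituted) from the face opposite the adjacent C8a methyl and α-protonation of the copper dienolate by methanol leaves C6=C7 and the C5 methylene, so boron stands in for the 8-OH with the correct configuration.

Step 9
Reactants: 18 (3R,3aR,8R,8aR)-3-hydroxy-6,8a-dimethyl-3-(propan-2-yl)-8-(4,4,5,5-tetramethyl-1,3,2-dioxaborolan-2-yl)-2,3,3a,5,8,8a-hexahydroazulene-1,4-dione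
Product: 19 (3R,3aS,4S,8R,8aR)-3,4-dihydroxy-6,8a-dimethyl-3-(propan-2-yl)-8-(4,4,5,5-tetramethyl-1,3,2-dioxaborolan-2-yl)-3,3a,4,5,8,8a-hexahydroazulen-1(2H)-one
Conditions: Me4NBH(OAc)3 (5 equiv), MeCN/AcOH 1:1, −30 → 0 °C
Reagents that add atoms: none
Why: hydroxyl-directed (Evans–Saksena) reduction, in which the tertiary C3–OH binds boron and delivers hydride to the α face of the C4 ketone through a six-membered transition state to give the 4β-alcohol (cis to H-3a), while the hindered C1 ketone (not reduced intermolecularly by this reagent and reachable from C3–OH only through a strained bridged transition state) and the allylboronate are left alone.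

Step 10
Reactants: 19 (3R,3aS,4S,8R,8aR)-3,4-dihydroxy-6,8a-dimethyl-3-(propan-2-yl)-8-(4,4,5,5-tetramethyl-1,3,2-dioxaborolan-2-yl)-3,3a,4,5,8,8a-hexahydroazulen-1(2H)-one; 20 4-acetoxy-3-methoxybenzoic acid
Product: 21 (3R,3aS,4S,8R,8aR)-3-hydroxy-6,8a-dimethyl-1-oxo-3-(propan-2-yl)-8-(4,4,5,5-tetramethyl-1,3,2-dioxaborolan-2-yl)-1,2,3,3a,4,5,8,8a-octahydroazulen-4-yl 4-acetoxy-3-methoxybenzoate
Conditions: EDC·HCl (2 equiv), DMAP (0.3 equiv), CH2Cl2, 20 °C
Reagents that add atoms: 4-acetoxy-3-methoxybenzoic acid 20, CC(=O)Oc1ccc(C(=O)O)cc1OC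
Why: Steglich esterification at the only secondary hydroxyl present (C3–OH is tertiary and the C8 oxygen is still masked as boron), so the acylation site is unambiguous; no stereocentre changes.

Step 11
Reactants: 21 (3R,3aS,4S,8R,8aR)-3-hydroxy-6,8a-dimethyl-1-oxo-3-(propan-2-yl)-8-(4,4,5,5-tetramethyl-1,3,2-dioxaborolan-2-yl)-1,2,3,3a,4,5,8,8a-octahydroazulen-4-yl 4-acetoxy-3-methoxybenzoate
Product: 22 (3R,3aS,4S,8R,8aS)-3,8-dihydroxy-6,8a-dimethyl-1-oxo-3-(propan-2-yl)-1,2,3,3a,4,5,8,8a-octahydroazulen-4-yl 4-hydroxy-3-methoxybenzoate (CNP0233071.1)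
Conditions: NaBO3·4H2O (6 equiv), THF/H2O 1:1, 0 → 20 °C
Reagents that add atoms: sodium perborate, [Na+].[O-]OB=O
Why: oxidation of the allylic pinacol boronate with retention (1,2-shift of C8 from boron to oxygen, no allylic transposition) gives the 8-OH, and hydroperoxide anion in the same mildly basic medium cleaves the phenolic acetate much faster than the hindered secondary benzoate.

## Compound list

1 | 3-methylphenol (m-cresol) | Cc1cccc(O)c1 | starting material
2 | 2-methylpropanoyl chloride (isobutyryl chloride) | CC(C)C(Cl)=O | starting material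
3 | 3-methylphenyl 2-methylpropanoate | CC(C)C(=O)Oc1cccc(C)c1 | intermediate
4 | 1-(2-hydroxy-4-methylphenyl)-2-methylpropan-1-one | CC(C)C(=O)c1ccc(C)cc1O | intermediate
5 | (3aS,7aS)-2-allyl-1,3-bis(4-bromobenzyl)-2-chlorooctahydro-1H-1,3,2-benzodiazasilole | C=CC[Si]1(Cl)N(Cc2ccc(Br)cc2)[C@H]2CCCC[C@@H]2N1Cc1ccc(Br)cc1 | starting material
6 | 2-[(3R)-3-hydroxy-2-methylhex-5-en-3-yl]-5-methylphenol | C=CC[C@@](O)(C(C)C)c1ccc(C)cc1O | intermediate
7 | di-tert-butylsilyl bis(trifluoromethanesulfonate) | CC(C)(C)[Si](OS(=O)(=O)C(F)(F)F)(OS(=O)(=O)C(F)(F)F)C(C)(C)C | starting material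
8 | (4R)-2,2-di-tert-butyl-7-methyl-4-(propan-2-yl)-4-(prop-2-en-1-yl)-4H-1,3,2-benzodioxasiline | C=CC[C@]1(C(C)C)O[Si](C(C)(C)C)(C(C)(C)C)Oc2cc(C)ccc21 | intermediate
9 | 2-[(4R)-2,2-di-tert-butyl-7-methyl-4-(propan-2-yl)-4H-1,3,2-benzodioxasilin-4-yl]acetaldehyde | O=CC[C@]1(C(C)C)O[Si](C(C)(C)C)(C(C)(C)C)Oc2cc(C)ccc21 | intermediate
10 | 2-[(4R)-2,2-di-tert-butyl-7-methyl-4-(propan-2-yl)-4H-1,3,2-benzodioxasilin-4-yl]acetic acid | OC(=O)C[C@]1(C(C)C)O[Si](C(C)(C)C)(C(C)(C)C)Oc2cc(C)ccc21 | intermediate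
11 | diazoethane | CC=[N+]=[N-] | starting material
12 | 2-[(4R)-2,2-di-tert-butyl-7-methyl-4-(propan-2-yl)-4H-1,3,2-benzodioxasilin-4-yl]acetyl chloride | ClC(=O)C[C@]1(C(C)C)O[Si](C(C)(C)C)(C(C)(C)C)Oc2cc(C)ccc21 | intermediate
13 | 3-diazo-1-[(4R)-2,2-di-tert-butyl-7-methyl-4-(propan-2-yl)-4H-1,3,2-benzodioxasilin-4-yl]butan-2-one | CC(=[N+]=[N-])C(=O)C[C@]1(C(C)C)O[Si](C(C)(C)C)(C(C)(C)C)Oc2cc(C)ccc21 | intermediate
14 | norcaradiene valence isomer of 15 (cyclopropane C3a–C8–C8a, diene C4=C5/C6=C7, 8a-methyl over the six-membered ring) | C[C@]12[C@H]3C=C(C)C=C4O[Si](C(C)(C)C)(C(C)(C)C)O[C@@](C(C)C)(CC1=O)[C@@]243 | intermediate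
15 | (3R,8aR)-3,4-[(di-tert-butylsilanediyl)bis(oxy)]-6,8a-dimethyl-3-(propan-2-yl)-3,8a-dihydroazulen-1(2H)-one (C3a=C4 silyl enol ether, C5=C6, C7=C8; 8a-Me cis to 3-O) | C[C@@]12C=CC(C)=CC3=C1[C@](C(C)C)(CC2=O)O[Si](C(C)(C)C)(C(C)(C)C)O3 | intermediate
16 | (3R,3aR,8aR)-3-hydroxy-6,8a-dimethyl-3-(propan-2-yl)-2,3,3a,8a-tetrahydroazulene-1,4-dione (trans-fused) | C[C@@]12C=CC(C)=CC(=O)[C@H]1[C@](O)(C(C)C)CC2=O | intermediate
17 | bis(pinacolato)diboron | CC1(C)OB(OC1(C)C)B1OC(C)(C)C(C)(C)O1 | starting material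
18 | (3R,3aR,8R,8aR)-3-hydroxy-6,8a-dimethyl-3-(propan-2-yl)-8-(4,4,5,5-tetramethyl-1,3,2-dioxaborolan-2-yl)-2,3,3a,5,8,8a-hexahydroazulene-1,4-dione | C[C@@]12[C@H](B3OC(C)(C)C(C)(C)O3)C=C(C)CC(=O)[C@H]1[C@](O)(C(C)C)CC2=O | intermediate
19 | (3R,3aS,4S,8R,8aR)-3,4-dihydroxy-6,8a-dimethyl-3-(propan-2-yl)-8-(4,4,5,5-tetramethyl-1,3,2-dioxaborolan-2-yl)-3,3a,4,5,8,8a-hexahydroazulen-1(2H)-one | C[C@@]12[C@H](B3OC(C)(C)C(C)(C)O3)C=C(C)C[C@H](O)[C@H]1[C@](O)(C(C)C)CC2=O | intermediate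
20 | 4-acetoxy-3-methoxybenzoic acid (O-acetylvanillic acid) | CC(=O)Oc1ccc(C(=O)O)cc1OC | starting material
21 | (3R,3aS,4S,8R,8aR)-3-hydroxy-6,8a-dimethyl-1-oxo-3-(propan-2-yl)-8-(4,4,5,5-tetramethyl-1,3,2-dioxaborolan-2-yl)-1,2,3,3a,4,5,8,8a-octahydroazulen-4-yl 4-acetoxy-3-methoxybenzoate | C[C@@]12[C@H](B3OC(C)(C)C(C)(C)O3)C=C(C)C[C@H](OC(=O)c3ccc(OC(C)=O)c(OC)c3)[C@H]1[C@](O)(C(C)C)CC2=O | intermediate
22 | (3R,3aS,4S,8R,8aS)-3,8-dihydroxy-6,8a-dimethyl-1-oxo-3-(propan-2-yl)-1,2,3,3a,4,5,8,8a-octahydroazulen-4-yl 4-hydroxy-3-methoxybenzoate | COc1cc(C(=O)O[C@H]2CC(C)=C[C@@H](O)[C@@]3(C)C(=O)C[C@@](O)(C(C)C)[C@H]23)ccc1O | target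

## Step count and risks

Total steps: 11. Longest linear sequence: 11 (1 → 22).

The three steps most likely to fail:

**Step 6 (Buchner cyclisation).** The carbenoid may attack the oxygenated arene edge, insert into C–H, or undergo a 1,2-hydride shift. The fallback is a carbene-free anionic dearomatisation and ring expansion that sets out from 13 and comes back at 16. One equivalent of HBr in ether at −40 °C converts 13 into the α-bromoketone F1. TBAF (1.1 equiv, THF, 0 °C) cleaves the aryl O–Si bond first, and the phenoxide closes the five-membered ring by ipso C-alkylation to give the spirodienone F2, which still carries the C3 oxygen as its di-tert-butylfluorosilyl ether. KOtBu then forms the ketone enolate next to the spiro carbon; it adds to the neighbouring dienone terminus, and the resulting norcaradiene enolate opens to the trienolate of 16 (a net 1,2-vinyl shift, untested on this system). HF·pyridine removes the silyl group and gives 16.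

**Step 8 (1,6-borylation).** The δ-carbon is neopentyl and the aldol-type tertiary alcohol is base-sensitive. The fallback sets out from 16 and comes back at 22. mCPBA (NaHCO3, CH2Cl2, 0 °C) epoxidises the γ,δ-alkene anti to the 8a-methyl to give the epoxy-enone F3. SmI2 (THF/MeOH, −78 °C) opens the vinylogous epoxy ketone to the 8-hydroxy-β,γ-enone F4. TESCl/imidazole gives the 8-O-triethylsilyl ether F5. Directed reduction as in step 9 gives the diol F6, and esterification with 20 as in step 10 gives the ester F7. HF·pyridine followed by NH3/MeOH then gives 22.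

**Step 9 (directed reduction).** Delivery from the tertiary OH may be slow, or the C1 ketone may also be reduced. The fallback sets out from 18 and comes back at 21. L-Selectride (THF, −78 °C) attacks C4 from the less hindered β face (anti to the axial 8a-methyl) and spares the doubly neopentyl C1 ketone, giving the 4-epi-alcohol F8. Mitsunobu esterification with 20 (PPh3, DIAD, toluene, 0 → 20 °C) then inverts C4 and gives 21 directly.

## Further compounds

F1 | step 6 | 3-bromo-1-[(4R)-2,2-di-tert-butyl-7-methyl-4-(propan-2-yl)-4H-1,3,2-benzodioxasilin-4-yl]butan-2-one (both C3 epimers) | CC(Br)C(=O)C[C@]1(C(C)C)O[Si](C(C)(C)C)(C(C)(C)C)Oc2cc(C)ccc21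
F2 | step 6 | (4R)-4-{[di-tert-butyl(fluoro)silyl]oxy}-1,8-dimethyl-4-(propan-2-yl)spiro[4.5]deca-7,9-diene-2,6-dione | CC1C(=O)C[C@@](O[Si](F)(C(C)(C)C)C(C)(C)C)(C(C)C)C12C=CC(C)=CC2=O
F3 | step 8 | (3R,3aR,8aS)-7,8-epoxy-3-hydroxy-6,8a-dimethyl-3-(propan-2-yl)-2,3,3a,7,8,8a-hexahydroazulene-1,4-dione (epoxide anti to the 8a-methyl) | C[C@@]12[C@@H]3O[C@@H]3C(C)=CC(=O)[C@H]1[C@](O)(C(C)C)CC2=O
F4 | step 8 | (3R,3aR,8R,8aS)-3,8-dihydroxy-6,8a-dimethyl-3-(propan-2-yl)-2,3,3a,5,8,8a-hexahydroazulene-1,4-dione | C[C@@]12[C@H](O)C=C(C)CC(=O)[C@H]1[C@](O)(C(C)C)CC2=O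
F5 | step 8 | (3R,3aR,8R,8aS)-3-hydroxy-6,8a-dimethyl-3-(propan-2-yl)-8-[(triethylsilyl)oxy]-2,3,3a,5,8,8a-hexahydroazulene-1,4-dione | C[C@@]12[C@H](O[Si](CC)(CC)CC)C=C(C)CC(=O)[C@H]1[C@](O)(C(C)C)CC2=O
F6 | step 8 | (3R,3aS,4S,8R,8aS)-3,4-dihydroxy-6,8a-dimethyl-3-(propan-2-yl)-8-[(triethylsilyl)oxy]-3,3a,4,5,8,8a-hexahydroazulen-1(2H)-one | C[C@@]12[C@H](O[Si](CC)(CC)CC)C=C(C)C[C@H](O)[C@H]1[C@](O)(C(C)C)CC2=O
F7 | step 8 | (3R,3aS,4S,8R,8aS)-3-hydroxy-6,8a-dimethyl-1-oxo-3-(propan-2-yl)-8-[(triethylsilyl)oxy]-1,2,3,3a,4,5,8,8a-octahydroazulen-4-yl 4-acetoxy-3-methoxybenzoate | C[C@@]12[C@H](O[Si](CC)(CC)CC)C=C(C)C[C@H](OC(=O)c3ccc(OC(C)=O)c(OC)c3)[C@H]1[C@](O)(C(C)C)CC2=O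
F8 | step 9 | (3R,3aS,4R,8R,8aR)-3,4-dihydroxy-6,8a-dimethyl-3-(propan-2-yl)-8-(4,4,5,5-tetramethyl-1,3,2-dioxaborolan-2-yl)-3,3a,4,5,8,8a-hexahydroazulen-1(2H)-one | C[C@@]12[C@H](B3OC(C)(C)C(C)(C)O3)C=C(C)C[C@@H](O)[C@H]1[C@](O)(C(C)C)CC2=O
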